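At 8.0 d the flask was due to be read and one remedy chosen; Thursday's run is this same flask, followed so far to 144 h.

the same everywhere: left-handed substrate 1.5 M; right-handed substrate 1.5 M; gas 130 mM (held); free catalyst 240 mM; impurity 250 mM
- Thursday's: temperature 25 °C; the very flask that is asked about, followed so far
- Sunday's: temperature 10 °C; run made earlier
- flask: temperature 25 °C; time 8.0 d

| Thursday's: time / h | Thursday's: left-handed product / % | Sunday's: time / h | Sunday's: left-handed product / % |
|---|---|---|---|
| 30.0 | 29.4 | 60.0 | 31.3 |
| 60.0 | 37.0 | 120 | 41.4 |
| 96.0 | 38.0 | 192 | 45.1 |
| 120 | 39.8 | 240 | 46.0 |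
| 144 | 41.5 | 288 | 47.3 |

(readings scatter by 0.5 percentage points)

- free catalyst is single-handed; left-handed substrate and right-handed substrate are mirror images of each other, charged as a racemate, each of them at the stated concentration
- left-handed product that was removed still counts
- at the start none of the gas is in solution
- additions bring no volume worth counting

1. left-handed product, in percent of the left-handed substrate and right-handed substrate together first charged, at 8.0 d
2. the remedy with the largest gain of left-handed product, or "none" below 2 percentage points (noon / summer / spring / autumn / none)
3. left-handed product present, with what was taken out counted in, in percent of the left-handed substrate and right-handed substrate together first charged, after spring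
4. left-handed product present, with what was taken out counted in, in percent of the left-handed substrate and right-handed substrate together first charged, after autumn

- noon: change nothing and wait 8.0 d more
- summer: at 8.0 d raise the temperature by 10 K, then wait 8.0 d
- spring: at 8.0 d take out 90 % of the left-handed product then present, then wait 8.0 d
- autumn: at 8.0 d add free catalyst, 100 % of the amount charged, then wait 8.0 d

I began with two extreme versions of the flask. In one the catalyst lasted, and left-handed product ended at the ceiling of 50.0 %, the share of left-handed substrate in the charge. In the other the catalyst stopped at the bend of Thursday's run, and left-handed product stayed at 37.0 %, read at 60.0 h. The real flask lay between them, since Thursday's readings still rose to 41.5 %. Thursday's mean rate up to the first reading stood 13.4 times above its late rate, as read, while the left-handed substrate available fell by a factor of 5.88, so I read a loss of catalyst as well. At 120 h Sunday's colder run read 41.4 %, higher than Thursday's 39.8 % at the same time, and it went on to 47.3 % at 288 h, so the bend of Thursday's run was no chemical ceiling. With [impurity] at 250 mM close to [free catalyst] at 240 mM, I treated the catalyst as a stock of turns.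

I defined the turnover budget (turnover number) as left-handed product made up to the bend per free catalyst charged: 4.62. A straight line through Thursday's late readings gave 45.0 % at 8.0 d, which I took as my high end, with 41.5 % as my low end. I reckoned the second charge of autumn at a budget of 37.0 % of the charge, against a gap of 8.5 percentage points from Thursday's last reading to the ceiling, so I chose autumn.

The forecast, made from the same runs, gave 44 % (43 % to 45.2 %), chose autumn, and put spring at 48 % (46 % to 49.5 %) and autumn at 49.5 % (48.3 % to 50 %), holding that “the catalyst dies over time, probably poisoned by the roughly equimolar impurity, and dies faster when warm”. Its low end for the reading stood above mine.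

    free catalyst + right-handed substrate ⇌ catalyst intermediate B (K = 2.50 L mol⁻¹, k = 8.00 L mol⁻¹ h⁻¹, Ea = 59.0 kJ mol⁻¹, ΔH = −36.0 kJ mol⁻¹)
    partner + catalyst intermediate B → free catalyst + right-handed product (k = 2.00 L mol⁻¹ h⁻¹, Ea = 51.0 kJ mol⁻¹)
    free catalyst + impurity → spent catalyst (k = 2.40 L mol⁻¹ h⁻¹, Ea = 61.0 kJ mol⁻¹)
    free catalyst ⇌ dormant form (K = 5.30, k = 0.0760 h⁻¹, Ea = 101 kJ mol⁻¹, ΔH = −29.0 kJ mol⁻¹)
    partner + catalyst intermediate A → free catalyst + left-handed product (k = 4.80 L mol⁻¹ h⁻¹, Ea = 49.0 kJ mol⁻¹)
    free catalyst + left-handed substrate ⇌ catalyst intermediate A (K = 4.70 L mol⁻¹, k = 9.10 L mol⁻¹ h⁻¹, Ea = 62.0 kJ mol⁻¹, ΔH = −35.0 kJ mol⁻¹)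
    gas ⇌ partner, rate k7*(csat - [partner]) (kL = 5.60 h⁻¹)
    (constants at 25 °C)

The flask gave 42.5 % at 8.0 d, 45.2 % after spring and 50.0 % after autumn. By 19.2 h the flask held 58.0 % of its catalyst as spent catalyst, with impurity at 44.3 % of its charge and left-handed product at 24.2 %. By 192 h spent catalyst stood at 92.3 %, while free left-handed substrate stood at 15 % of its own charge. Against my reckoned budget of 37.0 %, autumn brought 7.5 points. A neighbour flask with 0.60 M of free catalyst, reckoned at 4.62 turns, had a budget of 92.5 %, above the ceiling of 50.0 %, and it gave 50.0 % at 192 h, with free left-handed substrate at 0 % of its charge.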